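**Retrosynthetic overview**
1. The obvious N-arylation of a finished 4-haloindole by a second indole is avoided; the lower (methoxy, N–H) indole is instead grown onto an N-aryl-5-bromoindole.
2. Rivularin B (12) ⇐ twofold C3/C3' bromination of bis-indole 10. The C5 and C5' bromines are carried from the start, because late bromination of the lower ring would go ortho to OMe (C6), not to C5.
3. 10 ⇐ acid 9 ⇐ ester 8 ⇐ key step: Hemetsberger–Knittel vinyl-nitrene C–H insertion of azidoacrylate 6. Only one ortho C–H is free, so the 4-N/5-Br/7-OMe pattern is fixed.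
4. 6 ⇐ aldehyde 3 + ethyl azidoacetate 4; 3 ⇐ metal-free SNAr of 5-bromoindole 2 on ortho-fluorobenzaldehyde 1 (the CHO activates the fluoride and later becomes C3).
5. Ring order: upper indole (bought) → C4–N1' bond → lower pyrrole ring → brominations.

Assumption: the SMILES has no stereodescriptor (no stereocentre, and the hindered C4–N1' axis is unspecified), so the compound is made as drawn with nothing stereochemical to set; compound 1 is taken as a catalogue building block, which I have not verified.

**Route**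

Step 1
Reactants: 1 3-bromo-2-fluoro-5-methoxybenzaldehyde; 2 5-bromo-1H-indole
Product: 3 3-bromo-2-(5-bromo-1H-indol-1-yl)-5-methoxybenzaldehyde
Conditions: Cs2CO3 (2 equiv), DMSO, 100 °C
Reagents that add atoms: none
Why: Nucleophilic aromatic substitution (SNAr): the fluoride is activated by the ortho formyl group, the indolide of 2 attacks through nitrogen, and without a transition metal both aryl bromides stay untouched.

Step 2
Reactants: 3 3-bromo-2-(5-bromo-1H-indol-1-yl)-5-methoxybenzaldehyde; 4 ethyl azidoacetate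
Product: 6 ethyl (Z)-2-azido-3-[3-bromo-2-(5-bromo-1H-indol-1-yl)-5-methoxyphenyl]prop-2-enoate, via azido aldol adduct 5 (not isolated)
Conditions: NaOEt (4 equiv), 4 (4 equiv), EtOH/THF, −15 to 0 °C
Reagents that add atoms: none
Why: Knoevenagel-type aldol condensation (first stage of the Hemetsberger–Knittel indole synthesis): the azidoacetate enolate adds to the non-enolisable aldehyde and E1cB loss of water gives the conjugated Z-azidocinnamate, the low temperature preserving the azide.

Step 3
Reactants: 6 ethyl (Z)-2-azido-3-[3-bromo-2-(5-bromo-1H-indol-1-yl)-5-methoxyphenyl]prop-2-enoate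
Product: 8 ethyl 5-bromo-4-(5-bromo-1H-indol-1-yl)-7-methoxy-1H-indole-2-carboxylate, via 2H-azirine 7 (not isolated)
Conditions: xylenes (0.05 M), 140 °C
Reagents that add atoms: none
Why: Hemetsberger–Knittel thermolysis: loss of N2 gives the azirine/vinyl nitrene, which closes onto the only free ortho C–H (the other ortho position carries the indolyl group), so the five-membered ring forms with unambiguous regiochemistry.

Step 4
Reactants: 8 ethyl 5-bromo-4-(5-bromo-1H-indol-1-yl)-7-methoxy-1H-indole-2-carboxylate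
Product: 9 5-bromo-4-(5-bromo-1H-indol-1-yl)-7-methoxy-1H-indole-2-carboxylic acid
Conditions: LiOH·H2O (5 equiv), THF/EtOH/H2O, 60 °C; then 1 M HCl
Reagents that add atoms: lithium hydroxide, [Li+].[OH-]
Why: Ester saponification (acyl–oxygen cleavage by hydroxide), to which the aryl bromides, the aryl ether and both indoles are inert.

Step 5
Reactants: 9 5-bromo-4-(5-bromo-1H-indol-1-yl)-7-methoxy-1H-indole-2-carboxylic acid
Product: 10 5-bromo-4-(5-bromo-1H-indol-1-yl)-7-methoxy-1H-indole
Conditions: Ag2CO3 (10 mol %), AcOH (5 mol %), DMSO, 120 °C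
Reagents that add atoms: none
Why: Silver-catalysed protodecarboxylation of a heteroaromatic α-carboxylic acid: the silver carboxylate extrudes CO2 to a 2-indolylsilver species that is protonated by AcOH, and monovalent silver does not insert into aryl bromides.

Step 6
Reactants: 10 5-bromo-4-(5-bromo-1H-indol-1-yl)-7-methoxy-1H-indole
Product: 12 rivularin B, via upper-ring monobromide 11 (not isolated)
Conditions: NBS (2.05 equiv), DMF, −40 to 0 °C, dark
Reagents that add atoms: N-bromosuccinimide, O=C1CCC(=O)N1Br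
Why: Electrophilic aromatic substitution: C3 is the most nucleophilic position of each indole, so two equivalents of NBS at low temperature brominate C3' and C3 before the benzenoid positions or C2 react (the order of the two brominations is presumed; either monobromide gives 12).

**Compound list**
1 | 3-bromo-2-fluoro-5-methoxybenzaldehyde | COc1cc(Br)c(F)c(C=O)c1 | starting material
2 | 5-bromo-1H-indole | Brc1ccc2[nH]ccc2c1 | starting material
3 | 3-bromo-2-(5-bromo-1H-indol-1-yl)-5-methoxybenzaldehyde | COc1cc(Br)c(-n2ccc3cc(Br)ccc32)c(C=O)c1 | intermediate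
4 | ethyl azidoacetate | CCOC(=O)CN=[N+]=[N-] | starting material
5 | ethyl 2-azido-3-[3-bromo-2-(5-bromo-1H-indol-1-yl)-5-methoxyphenyl]-3-hydroxypropanoate (aldol adduct, racemic diastereomer mixture, not isolated) | CCOC(=O)C(N=[N+]=[N-])C(O)c1cc(OC)cc(Br)c1-n1ccc2cc(Br)ccc21 | intermediate
6 | ethyl (Z)-2-azido-3-[3-bromo-2-(5-bromo-1H-indol-1-yl)-5-methoxyphenyl]prop-2-enoate | CCOC(=O)/C(N=[N+]=[N-])=C/c1cc(OC)cc(Br)c1-n1ccc2cc(Br)ccc21 | intermediate
7 | ethyl 2-[3-bromo-2-(5-bromo-1H-indol-1-yl)-5-methoxyphenyl]-2H-azirine-3-carboxylate (racemic, not isolated) | CCOC(=O)C1=NC1c1cc(OC)cc(Br)c1-n1ccc2cc(Br)ccc21 | intermediate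
8 | ethyl 5-bromo-4-(5-bromo-1H-indol-1-yl)-7-methoxy-1H-indole-2-carboxylate | CCOC(=O)c1cc2c(-n3ccc4cc(Br)ccc43)c(Br)cc(OC)c2[nH]1 | intermediate
9 | 5-bromo-4-(5-bromo-1H-indol-1-yl)-7-methoxy-1H-indole-2-carboxylic acid | OC(=O)c1cc2c(-n3ccc4cc(Br)ccc43)c(Br)cc(OC)c2[nH]1 | intermediate
10 | 5-bromo-4-(5-bromo-1H-indol-1-yl)-7-methoxy-1H-indole | COc1cc(Br)c(-n2ccc3cc(Br)ccc32)c2cc[nH]c12 | intermediate
11 | 5-bromo-4-(3,5-dibromo-1H-indol-1-yl)-7-methoxy-1H-indole (presumed first-formed monobromide, not isolated) | COc1cc(Br)c(-n2cc(Br)c3cc(Br)ccc32)c2cc[nH]c12 | intermediate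
12 | rivularin B, 3,5-dibromo-4-(3,5-dibromo-1H-indol-1-yl)-7-methoxy-1H-indole | COc1cc(Br)c(-n2cc(Br)c3cc(Br)ccc32)c2c(Br)c[nH]c12 | target

**Count**
Total steps: 6. Longest linear sequence: 6 steps (from 1 or 2 to 12).

**Three steps most likely to fail, with fallbacks**

Risk at step 2 (condensation of the hindered, ortho-indolyl aldehyde with the base-labile azidoacetate). The fallback sets out from 3 and comes back at 8. It replaces the azide by a nitro group as the nitrene source. Aldehyde 3 is condensed with ethyl nitroacetate (piperidinium acetate, toluene, 4 Å sieves, 80 °C) to give ethyl 2-nitro-3-[3-bromo-2-(5-bromo-1H-indol-1-yl)-5-methoxyphenyl]prop-2-enoate F4 as an E/Z mixture. Heating F4 in P(OEt)3 at 150 °C deoxygenates the nitro group (Cadogan–Sundberg type) to the same vinyl nitrene/azirine 7, which closes to ester 8.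

Risk at step 6 (twofold bromination: possible over-bromination at C2 or attack at C6 ortho to OMe). The fallback sets out from 8 and comes back at 12. It brominates while C2 of the lower indole is still blocked by the ester. NBS (2.1 equiv, DMF, 0 °C to rt) on 8 gives ethyl 3,5-dibromo-4-(3,5-dibromo-1H-indol-1-yl)-7-methoxy-1H-indole-2-carboxylate F5. LiOH hydrolysis gives 3,5-dibromo-4-(3,5-dibromo-1H-indol-1-yl)-7-methoxy-1H-indole-2-carboxylic acid F6. Protodecarboxylation with Ag2CO3/AcOH in DMSO, helped by the ortho bromine, then gives 12.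

Risk at step 1 (SNAr at a fluoride flanked by Br and deactivated by the para OMe, with a free aldehyde present). The fallback sets out from 1 and comes back at 3. It swaps the activating group for a smaller, non-electrophilic nitrile. Heating 1 with NH2OH·HCl in DMSO at 100 °C passes through 3-bromo-2-fluoro-5-methoxybenzaldehyde oxime F1 and dehydrates it in the same pot to 3-bromo-2-fluoro-5-methoxybenzonitrile F2. SNAr of F2 with 2 (Cs2CO3, DMF, 90 °C) gives 3-bromo-2-(5-bromo-1H-indol-1-yl)-5-methoxybenzonitrile F3. Half-reduction with iBu2AlH (toluene, −78 °C) and aqueous HCl hydrolysis of the imine return aldehyde 3.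

**Further compounds**
F1 | step 1 | (E)-3-bromo-2-fluoro-5-methoxybenzaldehyde oxime | COc1cc(Br)c(F)c(/C=N/O)c1
F2 | step 1 | 3-bromo-2-fluoro-5-methoxybenzonitrile | COc1cc(Br)c(F)c(C#N)c1
F3 | step 1 | 3-bromo-2-(5-bromo-1H-indol-1-yl)-5-methoxybenzonitrile | COc1cc(Br)c(-n2ccc3cc(Br)ccc32)c(C#N)c1
F4 | step 2 | ethyl 2-nitro-3-[3-bromo-2-(5-bromo-1H-indol-1-yl)-5-methoxyphenyl]prop-2-enoate (E/Z mixture) | CCOC(=O)C(=Cc1cc(OC)cc(Br)c1-n1ccc2cc(Br)ccc21)[N+](=O)[O-]
F5 | step 6 | ethyl 3,5-dibromo-4-(3,5-dibromo-1H-indol-1-yl)-7-methoxy-1H-indole-2-carboxylate | CCOC(=O)c1[nH]c2c(OC)cc(Br)c(-n3cc(Br)c4cc(Br)ccc43)c2c1Br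
F6 | step 6 | 3,5-dibromo-4-(3,5-dibromo-1H-indol-1-yl)-7-methoxy-1H-indole-2-carboxylic acid | OC(=O)c1[nH]c2c(OC)cc(Br)c(-n3cc(Br)c4cc(Br)ccc43)c2c1Br
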